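Numbering used for the target: the bicycle is C1 (acylal CH), O2, C3 (lactone C=O), C4 (CH2), C5 (bridgehead CH), C6 (CH–CO2Me), O7, C8 (one-carbon bridge). The decalin is primed: C1′ (CH–CH3), C2′ (quaternary), C3′, C4′, C4a′ (ring-fusion CH), C5′ (CMe2), C6′, C7′, C8′ (=CH), C8a′ (olefinic fusion carbon). Ring A is C4a′–C5′–C6′–C7′–C8′–C8a′; ring B is C1′–C2′–C3′–C4′–C4a′–C8a′.

## Analysis of the target

The target is a 2,7-dioxabicyclo[3.2.1]octan-3-one: a δ-lactone and a tetrahydrofuran that share the acylal carbon C1, the bridgehead C5 and the one-carbon bridge C8. C6 carries a methyl ester and C8 is bonded to the quaternary carbon C2′ of a 1,2,5,5-tetramethyl-octahydronaphthalene. There are seven stereocentres. On the bicycle, C1 follows from the bridging once C5 and C8 are fixed, the ester on C6 is exo, and the decalinyl group on C8 lies anti to the O7–C6 bridge. On the decalin, H-1′ and H-4a′ are cis, the methyl groups on C1′ and C2′ lie on the other face, and the C2′–C8 bond is equatorial and trans to the C1′ methyl group. The two stereochemical arrays meet in the single bond C8–C2′, between a tertiary and a quaternary carbon next to the C1′ stereocentre, so their absolute relation has to be imposed across that bond. Sensitive groups are the acylal at C1 (base, nucleophiles), the α-alkoxy ester proton at C6, and the trisubstituted C8′=C8a′ olefin, which acid can move to the tetrasubstituted C4a′=C8a′ position with loss of the C4a′ stereocentre. The hard points are the congested C8–C2′ bond with control at C2′, a ring-fusion CH with no angular substituent to direct it, and keeping the olefin in place. The strategy rests on ring A: the gem-dimethyl carbon C5′, the lone fusion hydrogen at C4a′ and the olefinic fusion carbon C8a′ are the imprint of a proton-initiated polyene cyclisation. Ring B completes the pattern if C2′ is read as a former ketone carbon and C1′ with its methyl group as the CH2CH3 of an ethyl branch, so the whole decalin maps onto 7, the ethyl homologue of geranylacetone.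

## Retrosynthetic reasoning

**24 ⇒ 22 (bonds O2–C1 and O7–C1).** Both C–O bonds at the acylal carbon are cut first, together with the silyl group on O7. The acylal is the most fragile function and is therefore made last. This exposes aldehyde acid 22, in which C1 is a formyl carbon, C3 a carboxyl carbon and C6 a silyl-protected carbinol. C1 needs no separate control, because only one bridged arrangement is possible once C5 and C8 are set. The forward step has to desilylate, close the lactol and lactonise under acid mild enough to leave C8′=C8a′ where it is.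

**22 ⇒ 21 ⇒ 19 (C1 joined to C3).** C1 and C3 are joined into a cyclopentene, enol silane 21, whose double bond is cleaved oxidatively in the forward direction. The five-membered ring holds the C5 and C8 substituents trans, and the enol ether differentiates the aldehyde and acid oxidation levels. The position of the enol double bond is guaranteed by the chlorine atom of 19: reductive removal of chlorine gives the enolate at that carbon only.

**19 ⇒ 11 + 18 (bond C8–C2′).** The bond between the two halves is cut as a tertiary radical plus an electron-poor olefin. Polar methods are not available for a quaternary carbon with no adjacent carbonyl group, whereas a radical addition has an early transition state and tolerates the congestion. The gain is convergence: two enantiopure pieces of similar size, oxalate 11 and chloroenone 18. The forward reaction has to add to the ring carbon C3 of 18 anti to its side chain (this sets C8 relative to C5), meet the radical on the face anti to the C1′ methyl group (this sets C2′), and keep the chlorine.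

**18 ⇒ 12 (through 17, 16, 15, 14, 13).** C5 and C6 of the target are the ring stereocentre and the carbinol carbon of 18. They are traced back to hydroxy lactone 14, in which a six-membered lactone bridges the cyclopentene. In bicyclic lactone 13 the future carbinol carbon can only be hydroxylated from the open face, and 13 comes from ketone 12 by ring expansion with migration of the bridgehead. One purchased stereochemical element, 12, thus controls both centres.

**11 ⇒ 9.** The oxalate is only an activated form of the tertiary alcohol; the carbinol configuration of 9 is lost when the radical forms.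

**9 ⇒ 7 (bonds C4a′–C5′ and C1′–C2′).** This is the key disconnection. All other skeletal bonds of the decalin are already present in the linear, achiral dienone 7. The forward step is a proton-initiated closure of ring A followed by a Prins closure of ring B inside a cyclase. It builds both rings, three stereocentres and the olefin position in one operation, and the enzyme supplies the absolute control at C4a′ that no substituent of 7 could.

**7 ⇒ 3 + 4 + 5, and 3 ⇒ 1 + 2.** The trisubstituted olefin of 7 must be geometrically pure, because its geometry decides how the chain folds. A sigmatropic route through a tertiary vinyl carbinol was not taken: ethyl and homoprenyl groups are too alike to bias the geometry, and the isomers would be hard to separate. Instead the olefin is made by syn addition of an ethyl–copper bond across alkyne 3, followed by conjugate addition of alkenylcopper 6 to enone 5 with retention. Alkyne 3 comes from bromide 1 and acetylide 2.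

## Alternatives that were turned down

**Alternative 1:** Ring B is cut at C1′–C2′ and C3′–C4′, a [4+2] retron. In the forward step an α-methyl enal, activated by a chiral Lewis acid of the protonated oxazaborolidine type, adds exo to a ring-A diene with adjacent exocyclic methylene and ethylidene groups to give octalin aldehyde A1.
- For: C2′ and C1′ are formed together under catalyst control, the "ortho" regiochemistry and the exo preference of α-substituted enals both point the right way, and the aldehyde is a handle on C2′.
- Against: A1 has its olefin at C4a′=C8a′, so the C4a′ hydrogen is missing and must be created later by a reductive transposition through the C8′ oxygen. The diene must be enantiopure with its ethylidene methyl group pointing outward against allylic strain. C5, C6 and C8 would then be built linearly on a neopentyl aldehyde with only weak 1,2-induction from C2′.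
- Comparison: on control of C2′ this route is stronger than the chosen one, which relies on the facial preference of a radical. The chosen route offers instead the olefin in its final place, C4a′ from the enzyme, and the whole bicycle delivered as one enantiopure piece.

**Alternative 2:** The bicycle is cut at O7–C1 and C5–C6. A hydroxymalonate diester adds through oxygen to C6 of a 5-decalinyl-2-pyranone, the ring is protonated, and the malonate carbon closes onto C4 to give the bridged geminal diester A2.
- For: the complete heterobicycle arises in one operation from a flat ring, without protecting groups and without a stereocentre at C6 during the annulation.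
- Against: the pyranone needs C2′ already attached to an sp2 carbon, so the difficult bond is moved, not solved. C1, C5 and C8 would be set relative to the decalin only by a freely rotating remote centre. The oxa-Michael step is reversible and the alkoxide can open the pyranone at its carbonyl. The second closure occurs next to the tert-alkyl-bearing carbon. One ester must then be removed in the presence of the acylal, although the thermodynamic preference for the exo ester would help there.
- Comparison: the endgame is shorter on paper. The chosen route offers a fragment union of a precedented type with C5 and C6 fixed beforehand in a small, rigid intermediate.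

**Alternative 3:** Only C1′–C2′ is cut. An aluminium-based Lewis acid activates an alkylidene malonate on the side chain, the ethylidene carbon of a ring-A allylsilane attacks its β-carbon, and silicon is lost to give decalinyl malonate A3.
- For: loss of silicon fixes the olefin at C8′=C8a′ without ambiguity, and C2′ and C1′ form in an intramolecular chair that places the bulky malonate equatorial, as the target requires.
- Against: the precursor needs an enantiopure ring A with the C4a′ centre, a defined allylic silane, a defined ethylidene geometry and a tetrasubstituted alkylidene malonate. That is the same C4a′ problem the enzyme solves in the chosen route, plus two more elements, and addition to a β,β-disubstituted acceptor is slow. After A3 the bicycle must again be grown linearly on a neopentyl carbon.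
- Comparison: this route is stronger on C2′ control and on olefin regiocontrol. The chosen route spends no steps on preparing ring A (9 is three steps from acyclic material) and is convergent.

Key step: step 3

## Route

Assumption: (1S,4S)-bicyclo[2.2.1]hept-5-en-2-one 12 is taken as a purchasable single enantiomer.
Assumption: the carbinol centre of 9 is drawn as the axial alcohol expected from a chair closure; either epimer would serve, because this centre becomes the radical.

Step 1
Reactants: 1 5-bromo-2-methylpent-2-ene; 2 lithium acetylide–ethylenediamine complex (LiC≡CH·H2NCH2CH2NH2)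
Product: 3 6-methylhept-5-en-1-yne
Conditions: DMSO, 0 °C → rt
Reagents that add atoms: none
Why: SN2 alkylation of an acetylide by a primary bromide; the remote trisubstituted olefin is inert.

Step 2
Reactants: 3 6-methylhept-5-en-1-yne; 4 ethylmagnesium bromide (EtMgBr); 5 but-3-en-2-one (methyl vinyl ketone)
Product: 7 (5E)-6-ethyl-10-methylundeca-5,9-dien-2-one, via alkenylcopper reagent 6 (not isolated)
Conditions: EtMgBr, CuBr·SMe2, Et2O/Me2S, −45 °C; 3, −25 °C; then 5, −78 → −30 °C; aq. NH4Cl
Reagents that add atoms: none
Why: Syn-carbocupration of the terminal alkyne puts ethyl on the internal carbon and copper cis to it, and conjugate addition of the alkenylcopper to the enone goes with retention. The new chain is therefore cis to ethyl and trans to the homoprenyl group, which should give the E olefin as a single geometric isomer.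

Step 3
Reactants: 7 (5E)-6-ethyl-10-methylundeca-5,9-dien-2-one
Product: 9 (1R,2S,4aS)-1,2,5,5-tetramethyl-1,2,3,4,4a,5,6,7-octahydronaphthalen-2-ol, via monocyclic ethylidene ketone 8 (not isolated)
Conditions: engineered squalene–hopene cyclase (Alicyclobacillus acidocaldarius, active-site variant selected from a library for monocyclisation and Prins activity), E. coli whole cells, citrate buffer pH 6, 0.1% SDS, 30 °C
Reagents that add atoms: none
Why: Proposed new method: the active-site acid of the cyclase protonates C9 of the terminal olefin of 7 (chain numbering), the C5=C6 olefin attacks the C10 cation in a chair fold (6-endo-trig cation–olefin closure of ring A, C5–C10 bond), and the C6 cation loses a proton from the ethyl CH2 to give the enzyme-bound (E)-ethylidene ketone 8. The same acid then activates the ketone and the ethylidene carbon attacks C2 (six-membered Prins or type-two carbonyl-ene closure of ring B, exo with respect to the C=O bond), after which the re-formed C6 cation loses H-7 to give the trisubstituted ring-A olefin of 9. The closest known reactions are the cyclase-mediated cyclisation of geranylacetone, of which 7 is the homologue with one more CH2, the cyclase-mediated Prins closure of citronellal, and the acid closure of dihydro-γ-ionone to α-ambrinol; their combination in one active site and the ethyl substrate are untested. C4a of 9 is fixed by the enzyme, which folds the chain in the pre-chair sense common to this cyclase class (S here). C1 is fixed in the second closure: the E-ethylidene reacting through a chair puts its methyl group equatorial and H-1 cis to H-4a, and the Z and E isomers can interconvert through the C6 cation. C2 is expected with the hydroxyl axial, but its configuration is irrelevant. The step needs proton loss to the side-chain olefin instead of capture of the C6 cation by the carbonyl oxygen, and it needs the tertiary alcohol to survive; the first is the property for which the variant is selected, and it is favoured by the ethyl group, which gives a trisubstituted instead of a 1,1-disubstituted exocyclic olefin.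

Step 4
Reactants: 9 (1R,2S,4aS)-1,2,5,5-tetramethyl-1,2,3,4,4a,5,6,7-octahydronaphthalen-2-ol
Product: 11 cesium 2-oxo-2-{[(1R,2S,4aS)-1,2,5,5-tetramethyl-1,2,3,4,4a,5,6,7-octahydronaphthalen-2-yl]oxy}acetate, via methyl oxalate diester 10 (not isolated)
Conditions: ClC(O)CO2Me, Et3N, DMAP (cat.), CH2Cl2, 0 °C → rt; then CsOH (1.0 equiv), THF/H2O, rt
Reagents that add atoms: methyl chlorooxoacetate COC(=O)C(=O)Cl; cesium hydroxide [Cs+].[OH-]
Why: DMAP-catalysed acylation of the tertiary alcohol by a small, very electrophilic acid chloride. One equivalent of hydroxide then cleaves the exposed methyl ester of the mixed oxalate in preference to the tertiary ester; no stereocentre is touched.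

Step 5
Reactants: 12 (1S,4S)-bicyclo[2.2.1]hept-5-en-2-one
Product: 13 (1S,5S)-2-oxabicyclo[3.2.1]oct-6-en-3-one
Conditions: mCPBA, NaHCO3 (solid buffer), CH2Cl2, 0 °C
Reagents that add atoms: 3-chloroperoxybenzoic acid OOC(=O)c1cccc(Cl)c1
Why: Baeyer–Villiger oxidation; the more substituted bridgehead carbon migrates with retention, and the buffer keeps the allylic lactone from acid-induced rearrangement.

Step 6
Reactants: 13 (1S,5S)-2-oxabicyclo[3.2.1]oct-6-en-3-one
Product: 14 (1S,4R,5R)-4-hydroxy-2-oxabicyclo[3.2.1]oct-6-en-3-one
Conditions: NaN(SiMe3)2, THF, −78 °C; 2-(phenylsulfonyl)-3-phenyloxaziridine, −78 °C; AcOH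
Reagents that add atoms: 2-(phenylsulfonyl)-3-phenyloxaziridine O=S(=O)(c1ccccc1)N1OC1c1ccccc1
Why: Electrophilic hydroxylation of the lactone enolate. The oxidant should enter C4 from the exo face, on the side of the methylene bridge, because the endo face is covered by the C6=C7 bridge; this sets the carbinol centre that becomes C6 of the target.

Step 7
Reactants: 14 (1S,4R,5R)-4-hydroxy-2-oxabicyclo[3.2.1]oct-6-en-3-one
Product: 15 methyl (2R)-2-hydroxy-2-[(1R,4S)-4-hydroxycyclopent-2-en-1-yl]acetate
Conditions: K2CO3 (cat.), MeOH, 0 °C
Reagents that add atoms: methanol CO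
Why: Transesterification opens the strained bridged lactone at the acyl carbon, so the ring C–O bond and the cis relation are kept; low temperature and catalytic base guard the α-hydroxy ester centre.

Step 8
Reactants: 15 methyl (2R)-2-hydroxy-2-[(1R,4S)-4-hydroxycyclopent-2-en-1-yl]acetate
Product: 16 methyl (2R)-2-hydroxy-2-[(1R)-4-oxocyclopent-2-en-1-yl]acetate
Conditions: MnO2, CH2Cl2, rt
Reagents that add atoms: none
Why: Activated manganese dioxide oxidises only the allylic alcohol; the neutral conditions leave the α-hydroxy ester and the γ-stereocentre of the enone alone.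

Step 9
Reactants: 16 methyl (2R)-2-hydroxy-2-[(1R)-4-oxocyclopent-2-en-1-yl]acetate
Product: 17 methyl (2R)-2-[(tert-butyldimethylsilyl)oxy]-2-[(1R)-4-oxocyclopent-2-en-1-yl]acetate
Conditions: TBSCl, imidazole, DMF, 0 °C → rt
Reagents that add atoms: tert-butyldimethylsilyl chloride CC(C)(C)[Si](C)(C)Cl
Why: Standard silylation; imidazole is too weak a base to deprotonate the γ-position of the enone, so neither epimerisation nor vinylogous retro-aldol cleavage is expected.

Step 10
Reactants: 17 methyl (2R)-2-[(tert-butyldimethylsilyl)oxy]-2-[(1R)-4-oxocyclopent-2-en-1-yl]acetate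
Product: 18 methyl (2R)-2-[(tert-butyldimethylsilyl)oxy]-2-[(1R)-3-chloro-4-oxocyclopent-2-en-1-yl]acetate
Conditions: PhICl2, pyridine, CH2Cl2, 0 °C → rt
Reagents that add atoms: (dichloroiodo)benzene ClI(Cl)c1ccccc1
Why: α-Chlorination of an enone by addition–elimination: chlorine adds across the C=C bond and pyridine removes the acidic α-hydrogen with loss of the β-chloride, which gives the 2-chloroenone.

Step 11
Reactants: 11 cesium 2-oxo-2-{[(1R,2S,4aS)-1,2,5,5-tetramethyl-1,2,3,4,4a,5,6,7-octahydronaphthalen-2-yl]oxy}acetate; 18 methyl (2R)-2-[(tert-butyldimethylsilyl)oxy]-2-[(1R)-3-chloro-4-oxocyclopent-2-en-1-yl]acetate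
Product: 19 methyl (2R)-2-[(tert-butyldimethylsilyl)oxy]-2-[(1R,2R)-3-chloro-4-oxo-2-[(1S,2R,4aS)-1,2,5,5-tetramethyl-1,2,3,4,4a,5,6,7-octahydronaphthalen-2-yl]cyclopentyl]acetate (chlorine-bearing carbon as a mixture of epimers)
Conditions: Ir[dF(CF3)ppy]2(dtbbpy)PF6 (1 mol%), H2O (10 equiv), DME/DMF 3:1, blue LEDs, 60 °C
Reagents that add atoms: none
Why: Photoredox Giese addition: the excited iridium complex oxidises the oxalate, loss of two CO2 gives the tertiary radical, which adds to ring carbon C3 of 18 anti to the C4 side chain; the α-chloro-α-keto radical is then reduced by the divalent iridium complex and protonated by water. The quaternary centre is expected to form by approach anti to the vicinal C1′ methyl group along the equatorial direction of ring B, which places the large substituent equatorial.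

Step 12
Reactants: 19 methyl (2R)-2-[(tert-butyldimethylsilyl)oxy]-2-[(1R,2R)-3-chloro-4-oxo-2-[(1S,2R,4aS)-1,2,5,5-tetramethyl-1,2,3,4,4a,5,6,7-octahydronaphthalen-2-yl]cyclopentyl]acetate
Product: 21 methyl (2R)-2-[(tert-butyldimethylsilyl)oxy]-2-[(1R,2S)-4-[(tert-butyldimethylsilyl)oxy]-2-[(1S,2S,4aS)-1,2,5,5-tetramethyl-1,2,3,4,4a,5,6,7-octahydronaphthalen-2-yl]cyclopent-3-en-1-yl]acetate, via lithium enolate 20 (not isolated)
Conditions: Me2CuLi (from CuI, MeLi), THF, −78 → −40 °C; then TBSCl, HMPA, −78 °C → rt
Reagents that add atoms: tert-butyldimethylsilyl chloride CC(C)(C)[Si](C)(C)Cl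
Why: Reductive removal of the α-chlorine by the cuprate gives the enolate regiospecifically at the former C–Cl carbon, and O-silylation fixes it as the enol silane. Base-mediated enolisation would not give this isomer selectively; the stereodescriptors of 21 change only because ligand priorities change.

Step 13
Reactants: 21 methyl (2R)-2-[(tert-butyldimethylsilyl)oxy]-2-[(1R,2S)-4-[(tert-butyldimethylsilyl)oxy]-2-[(1S,2S,4aS)-1,2,5,5-tetramethyl-1,2,3,4,4a,5,6,7-octahydronaphthalen-2-yl]cyclopent-3-en-1-yl]acetate
Product: 22 (3R,4R)-3-[(1R)-1-[(tert-butyldimethylsilyl)oxy]-2-methoxy-2-oxoethyl]-5-oxo-4-[(1S,2R,4aS)-1,2,5,5-tetramethyl-1,2,3,4,4a,5,6,7-octahydronaphthalen-2-yl]pentanoic acid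
Conditions: O3 (1.0 equiv, as a CH2Cl2 solution), CH2Cl2, −78 °C; then PPh3, −78 °C → rt; H2O
Reagents that add atoms: ozone [O-][O+]=O
Why: Ozonolysis of the enol silane gives the aldehyde at the former CH carbon and a silyl ester that is hydrolysed to the acid on work-up. The electron-rich enol ether should react ahead of the hindered trisubstituted ring-A olefin when ozone is dosed.

Step 14
Reactants: 22 (3R,4R)-3-[(1R)-1-[(tert-butyldimethylsilyl)oxy]-2-methoxy-2-oxoethyl]-5-oxo-4-[(1S,2R,4aS)-1,2,5,5-tetramethyl-1,2,3,4,4a,5,6,7-octahydronaphthalen-2-yl]pentanoic acid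
Product: 24 methyl (1S,5R,6R,8R)-3-oxo-8-[(1S,2R,4aS)-1,2,5,5-tetramethyl-1,2,3,4,4a,5,6,7-octahydronaphthalen-2-yl]-2,7-dioxabicyclo[3.2.1]octane-6-carboxylate, via lactol acid 23 (not isolated)
Conditions: HF·pyridine, THF, 0 °C → rt; then CSA (cat.), 4 Å MS, CH2Cl2, rt
Reagents that add atoms: none
Why: Desilylation frees the C6 hydroxyl, which closes onto the aldehyde to give the five-membered lactol, and acid-catalysed dehydrative lactonisation of the lactol hydroxyl with the acid completes the acylal. C1 can only form in the bridged sense dictated by C5 and C8, and the ester stays exo as set in step 6.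

## Compound list

1 | 5-bromo-2-methylpent-2-ene | CC(C)=CCCBr | starting material
2 | lithium acetylide–ethylenediamine complex | [Li]C#C.NCCN | starting material
3 | 6-methylhept-5-en-1-yne | C#CCCC=C(C)C | intermediate
4 | ethylmagnesium bromide | CC[Mg]Br | starting material
5 | but-3-en-2-one (methyl vinyl ketone) | CC(=O)C=C | starting material
6 | [(1E)-2-ethyl-6-methylhepta-1,5-dien-1-yl]copper, as its MgBr2 complex (copper cis to ethyl) | CC/C(CCC=C(C)C)=C\[Cu] | intermediate (not isolated)
7 | (5E)-6-ethyl-10-methylundeca-5,9-dien-2-one | CC(=O)CC/C=C(\CC)CCC=C(C)C | intermediate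
8 | 4-[(1S,2E)-2-ethylidene-6,6-dimethylcyclohexyl]butan-2-one | CC(=O)CC[C@@H]1/C(=C/C)CCCC1(C)C | intermediate (not isolated)
9 | (1R,2S,4aS)-1,2,5,5-tetramethyl-1,2,3,4,4a,5,6,7-octahydronaphthalen-2-ol | O[C@@]1(C)CC[C@@H]2C(=CCCC2(C)C)[C@H]1C | intermediate
10 | methyl (1R,2S,4aS)-1,2,5,5-tetramethyl-1,2,3,4,4a,5,6,7-octahydronaphthalen-2-yl oxalate | COC(=O)C(=O)O[C@@]1(C)CC[C@@H]2C(=CCCC2(C)C)[C@H]1C | intermediate (not isolated)
11 | cesium 2-oxo-2-{[(1R,2S,4aS)-1,2,5,5-tetramethyl-1,2,3,4,4a,5,6,7-octahydronaphthalen-2-yl]oxy}acetate | [Cs+].[O-]C(=O)C(=O)O[C@@]1(C)CC[C@@H]2C(=CCCC2(C)C)[C@H]1C | intermediate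
12 | (1S,4S)-bicyclo[2.2.1]hept-5-en-2-one | O=C1C[C@H]2C=C[C@@H]1C2 | starting material
13 | (1S,5S)-2-oxabicyclo[3.2.1]oct-6-en-3-one | O=C1C[C@H]2C=C[C@H](C2)O1 | intermediate
14 | (1S,4R,5R)-4-hydroxy-2-oxabicyclo[3.2.1]oct-6-en-3-one (hydroxyl exo) | O=C1[C@H](O)[C@H]2C=C[C@H](C2)O1 | intermediate
15 | methyl (2R)-2-hydroxy-2-[(1R,4S)-4-hydroxycyclopent-2-en-1-yl]acetate (ring substituents cis) | COC(=O)[C@H](O)[C@H]1C=C[C@@H](O)C1 | intermediate
16 | methyl (2R)-2-hydroxy-2-[(1R)-4-oxocyclopent-2-en-1-yl]acetate | COC(=O)[C@H](O)[C@H]1C=CC(=O)C1 | intermediate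
17 | methyl (2R)-2-[(tert-butyldimethylsilyl)oxy]-2-[(1R)-4-oxocyclopent-2-en-1-yl]acetate | COC(=O)[C@H](O[Si](C)(C)C(C)(C)C)[C@H]1C=CC(=O)C1 | intermediate
18 | methyl (2R)-2-[(tert-butyldimethylsilyl)oxy]-2-[(1R)-3-chloro-4-oxocyclopent-2-en-1-yl]acetate | COC(=O)[C@H](O[Si](C)(C)C(C)(C)C)[C@H]1C=C(Cl)C(=O)C1 | intermediate
19 | methyl (2R)-2-[(tert-butyldimethylsilyl)oxy]-2-[(1R,2R)-3-chloro-4-oxo-2-[(1S,2R,4aS)-1,2,5,5-tetramethyl-1,2,3,4,4a,5,6,7-octahydronaphthalen-2-yl]cyclopentyl]acetate (ring substituents trans; C–Cl epimers) | COC(=O)[C@H](O[Si](C)(C)C(C)(C)C)[C@@H]1CC(=O)C(Cl)[C@H]1[C@]2(C)CC[C@@H]3C(=CCCC3(C)C)[C@H]2C | intermediate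
20 | lithium enolate of the dechlorinated ketone: lithium (3S,4R)-4-[(1R)-1-[(tert-butyldimethylsilyl)oxy]-2-methoxy-2-oxoethyl]-3-[(1S,2S,4aS)-1,2,5,5-tetramethyl-1,2,3,4,4a,5,6,7-octahydronaphthalen-2-yl]cyclopent-1-en-1-olate | COC(=O)[C@H](O[Si](C)(C)C(C)(C)C)[C@@H]1CC(O[Li])=C[C@H]1[C@]2(C)CC[C@@H]3C(=CCCC3(C)C)[C@H]2C | intermediate (not isolated)
21 | methyl (2R)-2-[(tert-butyldimethylsilyl)oxy]-2-[(1R,2S)-4-[(tert-butyldimethylsilyl)oxy]-2-[(1S,2S,4aS)-1,2,5,5-tetramethyl-1,2,3,4,4a,5,6,7-octahydronaphthalen-2-yl]cyclopent-3-en-1-yl]acetate | COC(=O)[C@H](O[Si](C)(C)C(C)(C)C)[C@@H]1CC(O[Si](C)(C)C(C)(C)C)=C[C@H]1[C@]2(C)CC[C@@H]3C(=CCCC3(C)C)[C@H]2C | intermediate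
22 | (3R,4R)-3-[(1R)-1-[(tert-butyldimethylsilyl)oxy]-2-methoxy-2-oxoethyl]-5-oxo-4-[(1S,2R,4aS)-1,2,5,5-tetramethyl-1,2,3,4,4a,5,6,7-octahydronaphthalen-2-yl]pentanoic acid | COC(=O)[C@H](O[Si](C)(C)C(C)(C)C)[C@H](CC(=O)O)[C@@H](C=O)[C@]1(C)CC[C@@H]2C(=CCCC2(C)C)[C@H]1C | intermediate
23 | 2-[(2R,3R,4R)-5-hydroxy-2-(methoxycarbonyl)-4-[(1S,2R,4aS)-1,2,5,5-tetramethyl-1,2,3,4,4a,5,6,7-octahydronaphthalen-2-yl]oxolan-3-yl]acetic acid (lactol anomers) | COC(=O)[C@@H]1OC(O)[C@@H]([C@]2(C)CC[C@@H]3C(=CCCC3(C)C)[C@H]2C)[C@H]1CC(=O)O | intermediate (not isolated)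
24 | methyl (1S,5R,6R,8R)-3-oxo-8-[(1S,2R,4aS)-1,2,5,5-tetramethyl-1,2,3,4,4a,5,6,7-octahydronaphthalen-2-yl]-2,7-dioxabicyclo[3.2.1]octane-6-carboxylate | COC(=O)[C@@H]1O[C@H]2OC(=O)C[C@@H]1[C@@H]2[C@]1(C)CC[C@@H]2C(=CCCC2(C)C)[C@H]1C | target

## Step count and risks

Total: 14 steps. Longest linear sequence: 10 steps (steps 5–10, then 11–14, from 12). The decalin branch is 8 steps (steps 1–4, then 11–14).

**Step 3 (key step, proposed new method).** The most likely failures are capture of the C6 cation by the carbonyl oxygen to give a bicyclic enol ether, arrest at the monocyclic stage 8, a poor fit of the ethyl group in the active site, and reaction through the Z-ethylidene, which would give the C1′ epimer. The fallback uses no enzyme and resolves through the enantiopure coupling partner; it sets out from 5 and comes back at 19. Commercial 3-methylcyclohex-2-en-1-one is treated with Me2CuLi and the enolate is trapped with Me3SiCl to give 3,3-dimethyl-1-[(trimethylsilyl)oxy]cyclohex-1-ene F1. TiCl4-mediated Mukaiyama–Michael addition of F1 to 5 gives racemic 3,3-dimethyl-2-(3-oxobutyl)cyclohexan-1-one F2. KOH in MeOH closes it by aldol condensation (Robinson annulation) to racemic 5,5-dimethyl-4,4a,5,6,7,8-hexahydronaphthalen-2(3H)-one F3. Deconjugative α-methylation through the heteroannular dienolate (t-BuOK, t-BuOH, then MeI, with kinetic α-protonation on quench) gives racemic (1R,4aS)-1,5,5-trimethyl-3,4,4a,5,6,7-hexahydronaphthalen-2(1H)-one F4 with the methyl group equatorial. MeMgBr with CeCl3 gives racemic 1,2,5,5-tetramethyl-1,2,3,4,4a,5,6,7-octahydronaphthalen-2-ol F5. The conditions of step 4 convert F5 into the racemic methyl oxalate F6 and the racemic cesium oxalate F7. Coupling of F7 with enantiopure 18 under the conditions of step 11 should give 19 together with its diastereomer from the mirror-image radical F8; the two are separated by chromatography and the route continues from 19.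

**Step 11.** The risks are poor facial selectivity at the tertiary radical (only the vicinal C1′ methyl group and the equatorial preference of a bulky acceptor differentiate the faces), slow addition to a β-carbon flanked by a branched substituent, reduction of the C–Cl bond by the reduced photocatalyst, and base-induced loss of the silyloxy group from 18 at 60 °C. The fallback changes the radical precursor and the redox manifold; it sets out from 9 and comes back at 19. Alcohol 9 is treated with oxalyl chloride and then N-hydroxyphthalimide and Et3N to give the N-phthalimidoyl oxalate 1,3-dioxoisoindolin-2-yl (1R,2S,4aS)-1,2,5,5-tetramethyl-1,2,3,4,4a,5,6,7-octahydronaphthalen-2-yl oxalate F9. F9 is fragmented reductively with Ru(bpy)3(PF6)2, diethyl 2,6-dimethyl-1,4-dihydropyridine-3,5-dicarboxylate and i-Pr2NEt·HBF4 under visible light at room temperature in the presence of 18. There the α-keto radical is quenched by hydrogen-atom transfer, the medium is not basic, and the lower temperature should sharpen the face selection.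

**Step 13.** The risk is competing ozonolysis of the C8′=C8a′ olefin if the two double bonds are not differentiated well enough. The fallback replaces ozone by a two-stage cleavage; it sets out from 21 and comes back at 22. Catalytic OsO4 with N-methylmorpholine N-oxide hydroxylates the more electron-rich enol silane and, after loss of the silyl group, gives the α-hydroxy ketone methyl (2R)-2-[(tert-butyldimethylsilyl)oxy]-2-[(1R,2R)-3-hydroxy-4-oxo-2-[(1S,2R,4aS)-1,2,5,5-tetramethyl-1,2,3,4,4a,5,6,7-octahydronaphthalen-2-yl]cyclopentyl]acetate F10. NaIO4 in aqueous THF then cleaves the ketol to aldehyde acid 22.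

**Step 6.** The risk is attack of the oxidant on the endo face, or a mixture of faces, because the methylene bridge also shields the exo face to some degree. The fallback corrects the centre by inversion; it sets out from 13 and comes back at 15. If the endo alcohol (1S,4S,5R)-4-hydroxy-2-oxabicyclo[3.2.1]oct-6-en-3-one F11 is formed, Mitsunobu reaction with 4-nitrobenzoic acid (PPh3, diisopropyl azodicarboxylate) brings the nucleophile in from the open exo face and gives (1S,4R,5R)-3-oxo-2-oxabicyclo[3.2.1]oct-6-en-4-yl 4-nitrobenzoate F12. K2CO3 in MeOH then removes the benzoate and opens the lactone in one operation to give 15.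

**Step 14.** The risks are acid-induced migration of the C8′=C8a′ olefin to the tetrasubstituted position (loss of C4a′), epimerisation at C8 through the enol of the open aldehyde, and incomplete lactonisation. The fallback avoids acid catalysis; it sets out from 22 and comes back at 24. Buffered fluoride (Bu4NF with AcOH, THF) removes the silyl group and lactol acid 23 is isolated. The lactone is then closed by activating the carboxyl group (N-(3-dimethylaminopropyl)-N′-ethylcarbodiimide hydrochloride, DMAP, CH2Cl2) so that the lactol hydroxyl is acylated under neutral conditions.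

## Further compounds

F1 | step 3 | 3,3-dimethyl-1-[(trimethylsilyl)oxy]cyclohex-1-ene | C[Si](C)(C)OC1=CC(C)(C)CCC1
F2 | step 3 | rac-3,3-dimethyl-2-(3-oxobutyl)cyclohexan-1-one | CC(=O)CCC1C(=O)CCCC1(C)C
F3 | step 3 | rac-5,5-dimethyl-4,4a,5,6,7,8-hexahydronaphthalen-2(3H)-one | O=C1CCC2C(=C1)CCCC2(C)C
F4 | step 3 | rac-(1R,4aS)-1,5,5-trimethyl-3,4,4a,5,6,7-hexahydronaphthalen-2(1H)-one (one enantiomer drawn) | O=C1CC[C@@H]2C(=CCCC2(C)C)[C@H]1C
F5 | step 3 | rac-(1R,4aS)-1,2,5,5-tetramethyl-1,2,3,4,4a,5,6,7-octahydronaphthalen-2-ol (one enantiomer drawn, C2 either) | OC1(C)CC[C@@H]2C(=CCCC2(C)C)[C@H]1C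
F6 | step 3 | rac-methyl (1R,4aS)-1,2,5,5-tetramethyl-1,2,3,4,4a,5,6,7-octahydronaphthalen-2-yl oxalate (one enantiomer drawn) | COC(=O)C(=O)OC1(C)CC[C@@H]2C(=CCCC2(C)C)[C@H]1C
F7 | step 3 | rac-cesium 2-oxo-2-{[(1R,4aS)-1,2,5,5-tetramethyl-1,2,3,4,4a,5,6,7-octahydronaphthalen-2-yl]oxy}acetate (one enantiomer drawn) | [Cs+].[O-]C(=O)C(=O)OC1(C)CC[C@@H]2C(=CCCC2(C)C)[C@H]1C
F8 | step 3 | methyl (2R)-2-[(tert-butyldimethylsilyl)oxy]-2-[(1R,2R)-3-chloro-4-oxo-2-[(1R,2S,4aR)-1,2,5,5-tetramethyl-1,2,3,4,4a,5,6,7-octahydronaphthalen-2-yl]cyclopentyl]acetate | COC(=O)[C@H](O[Si](C)(C)C(C)(C)C)[C@@H]1CC(=O)C(Cl)[C@H]1[C@@]2(C)CC[C@H]3C(=CCCC3(C)C)[C@@H]2C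
F9 | step 11 | 1,3-dioxoisoindolin-2-yl (1R,2S,4aS)-1,2,5,5-tetramethyl-1,2,3,4,4a,5,6,7-octahydronaphthalen-2-yl oxalate | O=C(ON1C(=O)c2ccccc2C1=O)C(=O)O[C@@]1(C)CC[C@@H]2C(=CCCC2(C)C)[C@H]1C
F10 | step 13 | methyl (2R)-2-[(tert-butyldimethylsilyl)oxy]-2-[(1R,2R)-3-hydroxy-4-oxo-2-[(1S,2R,4aS)-1,2,5,5-tetramethyl-1,2,3,4,4a,5,6,7-octahydronaphthalen-2-yl]cyclopentyl]acetate | COC(=O)[C@H](O[Si](C)(C)C(C)(C)C)[C@@H]1CC(=O)C(O)[C@H]1[C@]2(C)CC[C@@H]3C(=CCCC3(C)C)[C@H]2C
F11 | step 6 | (1S,4S,5R)-4-hydroxy-2-oxabicyclo[3.2.1]oct-6-en-3-one | O=C1[C@@H](O)[C@H]2C=C[C@H](C2)O1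
F12 | step 6 | (1S,4R,5R)-3-oxo-2-oxabicyclo[3.2.1]oct-6-en-4-yl 4-nitrobenzoate | O=C1[C@H](OC(=O)c2ccc(cc2)[N+](=O)[O-])[C@H]2C=C[C@H](C2)O1
F0 | step 14 | none | none
A1 | alternative 1 | (1R,2R,8S)-8-[(tert-butyldimethylsilyl)oxy]-1,2,5,5-tetramethyl-1,2,3,4,5,6,7,8-octahydronaphthalene-2-carbaldehyde | O=C[C@]1(C)CCC2=C([C@@H](O[Si](C)(C)C(C)(C)C)CCC2(C)C)[C@H]1C
A2 | alternative 2 | dimethyl (1S,5R,8R)-3-oxo-8-[(1S,2R,4aS)-1,2,5,5-tetramethyl-1,2,3,4,4a,5,6,7-octahydronaphthalen-2-yl]-2,7-dioxabicyclo[3.2.1]octane-6,6-dicarboxylate | COC(=O)C1(C(=O)OC)O[C@H]2OC(=O)C[C@@H]1[C@@H]2[C@]3(C)CC[C@@H]4C(=CCCC4(C)C)[C@H]3C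
A3 | alternative 3 | dimethyl 2-[(1S,2R,4aS)-1,2,5,5-tetramethyl-1,2,3,4,4a,5,6,7-octahydronaphthalen-2-yl]propanedioate | COC(=O)C(C(=O)OC)[C@]1(C)CC[C@@H]2C(=CCCC2(C)C)[C@H]1C
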